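## Analysis of the target

Target 24 is (2,6-dihydroxy-3,4-dimethoxyphenyl)[(1S,2S,6S)-3-methyl-2-(3-methylbut-2-en-1-yl)-6-phenylcyclohex-3-en-1-yl]methanone: a pentasubstituted benzene (ring A) joined through a ketone to a tetrasubstituted cyclohexene. In ring A, A1 carries the ketone, A2 and A6 free hydroxyls, A3 and A4 methoxyls and A5 the only hydrogen, so the ketone sits between two oxygen-bearing carbons. The cyclohexene has three contiguous stereocentres, C1 (acyl), C2 (prenyl) and C6 (phenyl), all S. The acyl group is trans to both neighbours, prenyl and phenyl are cis to each other, and the ring alkene lies between C3 (methyl) and C4. The two trisubstituted alkenes exclude hydrogenolysis and make strong protic acid and electrophilic reagents dangerous; C1–H is alpha to the ketone, and ring A is electron-rich and easily oxidised. The difficulties are the bond between a hindered secondary acyl carbon and an arene position flanked by two oxygens, the stereotriad together with a defined alkene position, and telling the A2/A6 hydroxyls apart from the A3/A4 methoxyls. The strategy rests on one feature: the ketone carbon on A1 and the oxygen on A6 sit on adjacent ring carbons, exactly like the two ends of a carboxyl C–O bond, so an aryne spanning A1–A6 can be inserted into a carboxylic acid.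

## Retrosynthetic reasoning

**24 to 23.** The last bond cut is the O–CH3 bond at A2. Carrying this oxygen as a methyl ether lets ring A come from a symmetric commercial phenol and keeps ring A free of protecting groups. The ether is the only one ortho to the ketone, so the forward step must cleave it by chelation and leave A3, A4 and both alkenes alone.

**23 to 14 and 19.** The A1–acyl bond and the A6–O bond are cut together, which leads to acid 14 and, through silyl triflate 19, to aryne 21. This is the most hindered bond of the molecule, and insertion makes it without electrophilic substitution on a crowded arene. The gain is convergence: all stereochemistry sits in 14, all arene substitution in 19. The forward reaction needs oxygen attack at A6 only, acyl transfer faster than protonation of aryl anion 22, and no reaction at the alkenes.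

**19 to 16 to 15.** The C–Si and O–S bonds of 19 go back to bromophenol 16, and its C–Br bond to phenol 15. Because 15 is symmetric, bromination ortho to the hydroxyl has only one outcome.

**14 to 13 to 12.** The carboxyl group is traced back through methyl ester 13 to the tris(methylsulfanyl)methyl group of 12. This gives a carbon at the carboxyl oxidation level that can be introduced as a nucleophile and that tolerates the bases and organometallic reagents used before it is unmasked.

**12 to 11 to 9.** The C3–CH3 bond is cut and the C3=C4 alkene is traced to a ketone at C3 through enol triflate 11. The alkene position is then decided by kinetic enolisation, and a ketone at C3 makes C2 and C1 the alpha and beta carbons of an enone.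

**9 to 4, 5 and 6.** The C1–carbon bond and the C2–CH2 bond of the prenyl group are cut in one operation: conjugate addition of the anion of 5 to enone 4 and alkylation of the enolate with 6. The phenyl-bearing centre of 4 must control both new centres.

**4 to 3 to 1.** Enone 4 goes back through silyl enol ether 3 to the achiral ketone 1. A desymmetrising enolisation with a chiral lithium amide creates the single stereocentre from which the other two follow.

## Alternatives that were turned down

**Alternative 1:** The cyclohexene would be cut at C1–C6 and C2–C3, so that ring A enters at the start as beta-keto aldehyde A2 and the phenyl group as enone A3. In the forward step an amine catalyst promotes Michael addition of the doubly activated carbon of A2 to the beta-carbon of A3. Aldol condensation of the ethyl ketone alpha-carbon with the formyl group then closes the six-membered ring and gives cyclohexenone A1 with aroyl and phenyl trans.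
- For: the crowded aryl–ketone bond never has to be made, and the absolute configuration comes from a catalyst. On that last point it is stronger than the chosen route, which uses a stoichiometric chiral base.
- Against: in A1, C2 is an unsubstituted alkene carbon and C4 carries a ketone the target lacks. A conjugate prenylation is needed (allylic copper reagents tend to deliver the 1,1-dimethylallyl isomer or add to the carbonyl), then enolate triflation and reductive removal of the triflate. Both MOM ethers must then be removed with acid beside two acid-sensitive alkenes.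
- Against: the C1–H of A1 is flanked by the aryl ketone and is vinylogous to the enone carbonyl, so the double bond can migrate into conjugation. A2 itself costs several steps.
- Comparison: the chosen route sets prenyl, carboxyl carbon and their trans,trans relation in one substrate-controlled operation and needs no protecting group on ring A.

**Alternative 2:** Ring A itself is disconnected, at A1–A6 and A2–A3, into cyclobutenone A5 and silyloxyalkyne A6, which already carries the complete cyclohexene as a silylated carbinol. On heating, A5 opens in a four-electron electrocyclic step to a vinylketene and the electron-rich alkyne adds to the ketene in a [2+2] sense. The new cyclobutenone opens again, and six-electron closure with tautomerisation gives phenol A4.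
- For: the substitution pattern of ring A follows from connectivity alone, and the A2 and A6 oxygens emerge already distinguished from the methoxyls. On both points it is stronger than the chosen route, which depends on aryne regioselectivity and a selective ether cleavage.
- Against: A5 and A6 each need several steps; A6 requires reduction of the cyclohexene carboxyl carbon, alkynylation and conversion into a silyl ynol ether.
- Against: the vinylketene is formed hot beside two trisubstituted alkenes that can themselves add to ketenes.
- Against: after A4 the carbinol (two epimers) must be desilylated and oxidised on an oxidation-prone phenol and the second silyl group removed, about four operations where the chosen strategy needs one.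
- Comparison: the chosen strategy takes ring A intact from commercial 15 in two steps and reaches the ketone oxidation level directly.

**Alternative 3:** Only the cyclohexane part is disconnected, at the C1–carboxyl-carbon bond and the C2–CH2 bond of the prenyl group. The forward step is conjugate addition of a lithiated trithioorthoformate to an enantioenriched 4-arylcyclohexenone with trapping by the allylic bromide, giving A7.
- For: it sets the stereotriad in one flask under substrate control and is well precedented. A7 is the same compound as 9, and the chosen route uses this operation as a supporting step, so on ring stereochemistry the two are equal.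
- Against, as the strategic centre: it leaves the hardest bond unsolved. The arene would have to be added as a 2,6-dialkoxyaryl-metal to an aldehyde or thioester made from A7, a hindered nucleophile meeting a hindered electrophile.
- Against: carbinol oxidation and removal of two phenol protecting groups beside two methyl ethers would follow. Such groups are acid-labile (a risk to the alkenes) or hydrogenolytic (excluded), and about four extra operations result.
- Comparison: the chosen strategy keeps the advantage of A7 and adds a direct conversion of the acid into the ortho-hydroxyaryl ketone with the A6 hydroxyl free from the start.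

Key step: step 10

Remark on the chemistry: the (R,R)-configured lithium amide is assumed to give the (S)-enol ether 3, as with 4-alkylcyclohexanones; if the sense proves opposite, the (S,S)-amine is used and nothing else changes.

Remark on the chemistry: in the resolution fallback the enantiomer of 1-phenylethylamine that gives the less soluble salt with acid 14 is meant.

## Route

Step 1
Reactants: 1 4-phenylcyclohexan-1-one
Product: 3 (S)-trimethyl[(4-phenylcyclohex-1-en-1-yl)oxy]silane, via lithium (S)-4-phenylcyclohex-1-en-1-olate 2 (not isolated)
Conditions: (R,R)-[PhCH(Me)]2NLi (from the amine and n-BuLi), TMSCl present (in situ quench), THF, −100 °C; Et3N, aq. NaHCO3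
Reagents that add atoms: chlorotrimethylsilane, C[Si](C)(C)Cl
Why: Desymmetrising deprotonation of a prochiral 4-substituted cyclohexanone by a chiral lithium amide (Simpkins type); the C2-symmetric base removes one of the two enantiotopic axial alpha-protons, which fixes the remote phenyl-bearing carbon as S, and in situ silylation prevents enolate equilibration.

Step 2
Reactants: 3 (S)-trimethyl[(4-phenylcyclohex-1-en-1-yl)oxy]silane
Product: 4 (S)-4-phenylcyclohex-2-en-1-one
Conditions: Pd(OAc)2 (10 mol %), O2 (1 atm), DMSO, 25 °C
Reagents that add atoms: none
Why: Saegusa–Ito oxidation in its catalytic aerobic form; palladation of the enol ether at C2 and beta-hydride loss from C3 give the enone, and the stereocentre at C4 takes no part.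

Step 3
Reactants: 4 (S)-4-phenylcyclohex-2-en-1-one; 5 tris(methylsulfanyl)methane; 6 1-bromo-3-methylbut-2-ene (prenyl bromide)
Product: 9 (2S,3R,4S)-2-(3-methylbut-2-en-1-yl)-4-phenyl-3-[tris(methylsulfanyl)methyl]cyclohexan-1-one, via tris(methylsulfanyl)methyllithium 7 (not isolated), via lithium enolate of the adduct 8 (not isolated)
Conditions: 5, n-BuLi, THF, −78 °C; 4, −78 °C; then HMPA, 6, −78 → −20 °C
Reagents that add atoms: tris(methylsulfanyl)methane 5, CSC(SC)SC; prenyl bromide 6, CC(C)=CCBr
Why: Tandem conjugate addition–enolate alkylation (three-component coupling) with a soft sulfur-stabilised carbanion; the nucleophile enters C3 anti to the C4 phenyl group and prenyl bromide then enters C2 anti to the bulky tris(methylsulfanyl)methyl group, which gives the trans,trans array.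

Step 4
Reactants: 9 (2S,3R,4S)-2-(3-methylbut-2-en-1-yl)-4-phenyl-3-[tris(methylsulfanyl)methyl]cyclohexan-1-one
Product: 11 (4S,5R,6S)-6-(3-methylbut-2-en-1-yl)-4-phenyl-5-[tris(methylsulfanyl)methyl]cyclohex-1-en-1-yl trifluoromethanesulfonate, via lithium enolate toward the methylene 10 (not isolated)
Conditions: LiN(iPr)2, THF, −78 °C; N-(5-chloropyridin-2-yl)-N-triflyltriflamide (Comins' reagent), −78 → 0 °C
Reagents that add atoms: N-(5-chloropyridin-2-yl)-1,1,1-trifluoro-N-(trifluoromethylsulfonyl)methanesulfonamide, O=S(=O)(N(c1ccc(Cl)cn1)S(=O)(=O)C(F)(F)F)C(F)(F)F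
Why: Kinetic deprotonation takes a proton from the unsubstituted methylene and not from the shielded tertiary C–H next to the prenyl group, and O-triflation fixes that enolate as the enol triflate, which defines the position of the future ring alkene; no stereocentre is touched.

Step 5
Reactants: 11 (4S,5R,6S)-6-(3-methylbut-2-en-1-yl)-4-phenyl-5-[tris(methylsulfanyl)methyl]cyclohex-1-en-1-yl trifluoromethanesulfonate
Product: 12 (4S,5S,6S)-1-methyl-6-(3-methylbut-2-en-1-yl)-4-phenyl-5-[tris(methylsulfanyl)methyl]cyclohex-1-ene
Conditions: Me2CuLi (from MeLi and CuI, 4 equiv), THF, −20 → 0 °C; aq. NH4Cl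
Reagents that add atoms: lithium dimethylcuprate, [Li+].C[Cu-]C (made from methyllithium, [Li]C, and CuI)
Why: Coupling of an enol triflate with a lithium dialkylcuprate (McMurry–Scott type) replaces the triflate by methyl without moving the double bond; thioethers and isolated alkenes do not react with the cuprate.

Step 6
Reactants: 12 (4S,5S,6S)-1-methyl-6-(3-methylbut-2-en-1-yl)-4-phenyl-5-[tris(methylsulfanyl)methyl]cyclohex-1-ene
Product: 13 methyl (1S,2S,6S)-3-methyl-2-(3-methylbut-2-en-1-yl)-6-phenylcyclohex-3-ene-1-carboxylate
Conditions: HgCl2, HgO, MeOH/H2O (12:1), 25 °C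
Reagents that add atoms: methanol, CO; water, O
Why: Thiophilic divalent mercury removes the methylsulfanyl groups from the orthothioester and methanol and water intercept the sulfur-stabilised cations, ending at the methyl ester; HgCl2 buffered by HgO is a poor electrophile toward trisubstituted alkenes and the medium stays near neutral.

Step 7
Reactants: 13 methyl (1S,2S,6S)-3-methyl-2-(3-methylbut-2-en-1-yl)-6-phenylcyclohex-3-ene-1-carboxylate
Product: 14 (1S,2S,6S)-3-methyl-2-(3-methylbut-2-en-1-yl)-6-phenylcyclohex-3-ene-1-carboxylic acid
Conditions: KOH, MeOH/THF/H2O, 70 °C; then 1 M HCl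
Reagents that add atoms: potassium hydroxide, [K+].[OH-]
Why: Saponification of a hindered methyl ester; any base-induced epimerisation at C1 returns the same all-trans isomer, which is the most stable one.

Step 8
Reactants: 15 3,4,5-trimethoxyphenol
Product: 16 2-bromo-3,4,5-trimethoxyphenol
Conditions: NBS (1.0 equiv), CH2Cl2, −78 → 0 °C
Reagents that add atoms: N-bromosuccinimide, O=C1CCC(=O)N1Br
Why: Electrophilic bromination of a strongly activated phenol ortho to the hydroxyl; the two ortho positions are equivalent by symmetry and the para position is occupied, so one equivalent at low temperature should stop at the monobromide.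

Step 9
Reactants: 16 2-bromo-3,4,5-trimethoxyphenol
Product: 19 3,4,5-trimethoxy-2-(trimethylsilyl)phenyl trifluoromethanesulfonate, via (2-bromo-3,4,5-trimethoxyphenoxy)trimethylsilane 17 (not isolated), via lithium 3,4,5-trimethoxy-2-(trimethylsilyl)phenolate 18 (not isolated)
Conditions: (Me3Si)2NH, THF, reflux, then evaporate; n-BuLi, THF, −100 → −78 °C; Tf2O, −100 °C → rt
Reagents that add atoms: hexamethyldisilazane, C[Si](C)(C)N[Si](C)(C)C; trifluoromethanesulfonic anhydride, O=S(=O)(OS(=O)(=O)C(F)(F)F)C(F)(F)F
Why: O-Silylation, bromine–lithium exchange and 1,3-shift of silicon from oxygen to carbon (retro-Brook rearrangement) place the silyl group next to a lithium phenoxide, which the anhydride converts into the triflate; this is the standard entry to ortho-silylaryl triflates.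

Step 10
Reactants: 14 (1S,2S,6S)-3-methyl-2-(3-methylbut-2-en-1-yl)-6-phenylcyclohex-3-ene-1-carboxylic acid; 19 3,4,5-trimethoxy-2-(trimethylsilyl)phenyl trifluoromethanesulfonate
Product: 23 (6-hydroxy-2,3,4-trimethoxyphenyl)[(1S,2S,6S)-3-methyl-2-(3-methylbut-2-en-1-yl)-6-phenylcyclohex-3-en-1-yl]methanone, via caesium carboxylate 20 (not isolated), via 3,4,5-trimethoxybenzyne 21 (not isolated), via ortho-caesioaryl ester 22 (not isolated)
Conditions: 14, Cs2CO3 (0.5 equiv), MeOH, then evaporate and dry; 19 (1.1 equiv, in portions), CsF (3 equiv), THF, 125 °C, sealed tube; dilute HCl work-up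
Reagents that add atoms: aryne precursor 19, COc1cc(OS(=O)(=O)C(F)(F)F)c([Si](C)(C)C)c(OC)c1OC
Why: Fluoride attacks silicon of 19 and triflate leaves, giving aryne 21; the carboxylate oxygen of 20 adds to aryne carbon A6, the aryl anion 22 formed at A1 attacks its own ester carbonyl through a four-membered transition structure, and collapse of that alkoxide breaks the acyl–oxygen bond to give the ketone phenoxide, protonated on work-up. The closest known reaction is the fluoride-induced insertion of arynes into the C–O bond of carboxylic acids to give ortho-hydroxyaryl ketones; only the substrate is new, an alpha-branched acid with two trisubstituted alkenes. No ring is closed in the product and no stereocentre is formed; C1, the only centre that basic fluoride could epimerise, already has its most stable configuration. The step needs regioselectivity, which the methoxy group on A2 supplies: its inductive pull and the distortion it imposes on the aryne send the oxygen nucleophile to the remote carbon A6 and leave the negative charge on A1 beside that methoxy group. Carboxylate addition should outrun ene reaction with the two alkenes because the carboxylate is far more nucleophilic and the aryne is released slowly from sparingly soluble CsF. Acyl transfer must also outrun protonation of 22, which is why the acid is used as its dry caesium salt in THF and not as the free acid or in acetonitrile.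

Step 11
Reactants: 23 (6-hydroxy-2,3,4-trimethoxyphenyl)[(1S,2S,6S)-3-methyl-2-(3-methylbut-2-en-1-yl)-6-phenylcyclohex-3-en-1-yl]methanone
Product: 24 (2,6-dihydroxy-3,4-dimethoxyphenyl)[(1S,2S,6S)-3-methyl-2-(3-methylbut-2-en-1-yl)-6-phenylcyclohex-3-en-1-yl]methanone
Conditions: BCl3 (3 equiv), CH2Cl2, −78 → −20 °C; MeOH, then aq. NaHCO3
Reagents that add atoms: none
Why: Chelation-directed Lewis-acid cleavage of the aryl methyl ether ortho to the ketone; BCl3 binds the A6 phenol and the carbonyl oxygen, a further equivalent is held between the carbonyl and the A2 methoxy oxygen, and chloride removes that methyl group as chloromethane, while the A3 and A4 methoxyls lack this chelation and should survive at low temperature.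

## Compound list

1 | 4-phenylcyclohexan-1-one | O=C1CCC(c2ccccc2)CC1 | starting material
2 | lithium (S)-4-phenylcyclohex-1-en-1-olate | [Li]OC1=CC[C@@H](c2ccccc2)CC1 | intermediate (not isolated)
3 | (S)-trimethyl[(4-phenylcyclohex-1-en-1-yl)oxy]silane | C[Si](C)(C)OC1=CC[C@@H](c2ccccc2)CC1 | intermediate
4 | (S)-4-phenylcyclohex-2-en-1-one | O=C1C=C[C@@H](c2ccccc2)CC1 | intermediate
5 | tris(methylsulfanyl)methane | CSC(SC)SC | starting material
6 | 1-bromo-3-methylbut-2-ene (prenyl bromide) | CC(C)=CCBr | starting material
7 | tris(methylsulfanyl)methyllithium | [Li]C(SC)(SC)SC | intermediate (not isolated)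
8 | lithium (3R,4S)-4-phenyl-3-[tris(methylsulfanyl)methyl]cyclohex-1-en-1-olate | CSC(SC)(SC)[C@H]1C=C(O[Li])CC[C@@H]1c1ccccc1 | intermediate (not isolated)
9 | (2S,3R,4S)-2-(3-methylbut-2-en-1-yl)-4-phenyl-3-[tris(methylsulfanyl)methyl]cyclohexan-1-one | CSC(SC)(SC)[C@H]1[C@H](CC=C(C)C)C(=O)CC[C@@H]1c1ccccc1 | intermediate
10 | lithium (4S,5R,6S)-6-(3-methylbut-2-en-1-yl)-4-phenyl-5-[tris(methylsulfanyl)methyl]cyclohex-1-en-1-olate | CSC(SC)(SC)[C@H]1[C@H](CC=C(C)C)C(O[Li])=CC[C@@H]1c1ccccc1 | intermediate (not isolated)
11 | (4S,5R,6S)-6-(3-methylbut-2-en-1-yl)-4-phenyl-5-[tris(methylsulfanyl)methyl]cyclohex-1-en-1-yl trifluoromethanesulfonate | CSC(SC)(SC)[C@H]1[C@H](CC=C(C)C)C(OS(=O)(=O)C(F)(F)F)=CC[C@@H]1c1ccccc1 | intermediate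
12 | (4S,5S,6S)-1-methyl-6-(3-methylbut-2-en-1-yl)-4-phenyl-5-[tris(methylsulfanyl)methyl]cyclohex-1-ene | CSC(SC)(SC)[C@H]1[C@H](CC=C(C)C)C(C)=CC[C@@H]1c1ccccc1 | intermediate
13 | methyl (1S,2S,6S)-3-methyl-2-(3-methylbut-2-en-1-yl)-6-phenylcyclohex-3-ene-1-carboxylate | COC(=O)[C@H]1[C@H](CC=C(C)C)C(C)=CC[C@@H]1c1ccccc1 | intermediate
14 | (1S,2S,6S)-3-methyl-2-(3-methylbut-2-en-1-yl)-6-phenylcyclohex-3-ene-1-carboxylic acid | OC(=O)[C@H]1[C@H](CC=C(C)C)C(C)=CC[C@@H]1c1ccccc1 | intermediate
15 | 3,4,5-trimethoxyphenol | COc1cc(O)cc(OC)c1OC | starting material
16 | 2-bromo-3,4,5-trimethoxyphenol | COc1cc(O)c(Br)c(OC)c1OC | intermediate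
17 | (2-bromo-3,4,5-trimethoxyphenoxy)trimethylsilane | COc1cc(O[Si](C)(C)C)c(Br)c(OC)c1OC | intermediate (not isolated)
18 | lithium 3,4,5-trimethoxy-2-(trimethylsilyl)phenolate | COc1cc(O[Li])c([Si](C)(C)C)c(OC)c1OC | intermediate (not isolated)
19 | 3,4,5-trimethoxy-2-(trimethylsilyl)phenyl trifluoromethanesulfonate | COc1cc(OS(=O)(=O)C(F)(F)F)c([Si](C)(C)C)c(OC)c1OC | intermediate
20 | caesium (1S,2S,6S)-3-methyl-2-(3-methylbut-2-en-1-yl)-6-phenylcyclohex-3-ene-1-carboxylate | [Cs+].[O-]C(=O)[C@H]1[C@H](CC=C(C)C)C(C)=CC[C@@H]1c1ccccc1 | intermediate (not isolated)
21 | 3,4,5-trimethoxybenzyne (1,2-didehydro-3,4,5-trimethoxybenzene) | COC1=C(OC)C(OC)=CC#C1 | intermediate (not isolated)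
22 | 2-caesio-3,4,5-trimethoxyphenyl (1S,2S,6S)-3-methyl-2-(3-methylbut-2-en-1-yl)-6-phenylcyclohex-3-ene-1-carboxylate (aryl anion, caesium salt) | [Cs+].COc1cc(OC(=O)[C@H]2[C@H](CC=C(C)C)C(C)=CC[C@@H]2c2ccccc2)[c-]c(OC)c1OC | intermediate (not isolated)
23 | (6-hydroxy-2,3,4-trimethoxyphenyl)[(1S,2S,6S)-3-methyl-2-(3-methylbut-2-en-1-yl)-6-phenylcyclohex-3-en-1-yl]methanone | COc1cc(O)c(C(=O)[C@H]2[C@H](CC=C(C)C)C(C)=CC[C@@H]2c2ccccc2)c(OC)c1OC | intermediate
24 | (2,6-dihydroxy-3,4-dimethoxyphenyl)[(1S,2S,6S)-3-methyl-2-(3-methylbut-2-en-1-yl)-6-phenylcyclohex-3-en-1-yl]methanone | COc1cc(O)c(C(=O)[C@H]2[C@H](CC=C(C)C)C(C)=CC[C@@H]2c2ccccc2)c(O)c1OC | target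

## Step count and least certain steps

Total step count: 11 (seven to acid 14, two to aryne precursor 19, the insertion, the ether cleavage). Longest linear sequence: 9 steps (steps 1–7, 10 and 11).

**Step 10 (key step).** The most likely failure is protonation of aryl anion 22 before acyl transfer, so that the reaction stops at the aryl ester; traces of water, bifluoride, or an internal proton shift from C1–H could supply the proton. Further risks are ene reaction of the aryne with the alkenes, leakage of regioselectivity, and arylation of the product phenoxide by a second aryne. Fallback, setting out from 14 and 16: esterification (DCC, DMAP, CH2Cl2) should give 2-bromo-3,4,5-trimethoxyphenyl (1S,2S,6S)-3-methyl-2-(3-methylbut-2-en-1-yl)-6-phenylcyclohex-3-ene-1-carboxylate F1. Bromine–lithium exchange with n-BuLi in THF at −100 °C then generates the lithium analogue of 22 without any aryne and at a temperature where proton transfer is slow. The same migration of the acyl group from oxygen to carbon (anionic Fries-type rearrangement) returns to the route at 23, with the regiochemistry fixed by the position of bromine.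

**Step 11.** Hydrogen chloride set free when BCl3 meets the free phenol may add to the prenyl or ring alkene or trigger cyclisation, and over-cleavage at A3 is possible if the mixture warms. Fallback, setting out from 23: acetylation of the A6 hydroxyl (Ac2O, pyridine, DMAP) gives 3,4,5-trimethoxy-2-{[(1S,2S,6S)-3-methyl-2-(3-methylbut-2-en-1-yl)-6-phenylcyclohex-3-en-1-yl]carbonyl}phenyl acetate F2. With no O–H present, BCl3 at −78 °C releases no acid and can only be held between the carbonyl and the A2 methoxy group. A buffered quench should give 3-hydroxy-4,5-dimethoxy-2-{[(1S,2S,6S)-3-methyl-2-(3-methylbut-2-en-1-yl)-6-phenylcyclohex-3-en-1-yl]carbonyl}phenyl acetate F3, and K2CO3 in methanol removes the acetate to return at 24.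

**Step 3.** Proton exchange between enolate 8 and alkylated ketone, or gamma-deprotonation of 4 by the basic carbanion, could lead to incomplete or regiochemically scrambled alkylation and to erosion of the phenyl-bearing centre. Fallback, setting out from 4: the conjugate addition is run alone and quenched with TMSCl to give trimethyl({(3R,4S)-4-phenyl-3-[tris(methylsulfanyl)methyl]cyclohex-1-en-1-yl}oxy)silane F4, which is isolated. MeLi in THF then regenerates enolate 8 free of thioorthoformate and amine, and alkylation with 6 in the presence of HMPA returns to the route at 9.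

**Step 1.** Discrimination between the two enantiotopic alpha-protons may be incomplete, so that the whole series is carried with insufficient enantiopurity. Fallback, setting out from 14 of insufficient enantiopurity: crystallisation of 1-phenylethylammonium (1S,2S,6S)-3-methyl-2-(3-methylbut-2-en-1-yl)-6-phenylcyclohex-3-ene-1-carboxylate F5 (from the appropriate amine enantiomer) and release of the acid with dilute HCl returns to 14. This replaces asymmetric induction by classical resolution and would work even from racemic material.

**Step 5.** Coupling at the hindered enol triflate may be slow, with loss of the triflate by reduction or with copper held by the three thioether groups. Fallback, setting out from 9 and bypassing steps 4 and 5: condensation with 2,4,6-triisopropylbenzenesulfonohydrazide gives N'-[(2S,3R,4S)-2-(3-methylbut-2-en-1-yl)-4-phenyl-3-[tris(methylsulfanyl)methyl]cyclohexylidene]-2,4,6-triisopropylbenzenesulfonohydrazide F6. Treatment with n-BuLi (2.2 equiv, THF, −78 → 0 °C; Shapiro reaction) forms the vinyllithium on the methylene side, and quenching with MeI returns to the route at 12.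

## Further compounds

F1 | step 10 | 2-bromo-3,4,5-trimethoxyphenyl (1S,2S,6S)-3-methyl-2-(3-methylbut-2-en-1-yl)-6-phenylcyclohex-3-ene-1-carboxylate | COc1cc(OC(=O)[C@H]2[C@H](CC=C(C)C)C(C)=CC[C@@H]2c2ccccc2)c(Br)c(OC)c1OC
F2 | step 11 | 3,4,5-trimethoxy-2-{[(1S,2S,6S)-3-methyl-2-(3-methylbut-2-en-1-yl)-6-phenylcyclohex-3-en-1-yl]carbonyl}phenyl acetate | COc1cc(OC(C)=O)c(C(=O)[C@H]2[C@H](CC=C(C)C)C(C)=CC[C@@H]2c2ccccc2)c(OC)c1OC
F3 | step 11 | 3-hydroxy-4,5-dimethoxy-2-{[(1S,2S,6S)-3-methyl-2-(3-methylbut-2-en-1-yl)-6-phenylcyclohex-3-en-1-yl]carbonyl}phenyl acetate | COc1cc(OC(C)=O)c(C(=O)[C@H]2[C@H](CC=C(C)C)C(C)=CC[C@@H]2c2ccccc2)c(O)c1OC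
F4 | step 3 | trimethyl({(3R,4S)-4-phenyl-3-[tris(methylsulfanyl)methyl]cyclohex-1-en-1-yl}oxy)silane | CSC(SC)(SC)[C@H]1C=C(O[Si](C)(C)C)CC[C@@H]1c1ccccc1
F5 | step 1 | 1-phenylethylammonium (1S,2S,6S)-3-methyl-2-(3-methylbut-2-en-1-yl)-6-phenylcyclohex-3-ene-1-carboxylate (the amine, a single enantiomer, is drawn without its configuration) | CC([NH3+])c1ccccc1.[O-]C(=O)[C@H]1[C@H](CC=C(C)C)C(C)=CC[C@@H]1c1ccccc1
F6 | step 5 | N'-[(2S,3R,4S)-2-(3-methylbut-2-en-1-yl)-4-phenyl-3-[tris(methylsulfanyl)methyl]cyclohexylidene]-2,4,6-triisopropylbenzenesulfonohydrazide | CSC(SC)(SC)[C@H]1[C@H](CC=C(C)C)C(=NNS(=O)(=O)c2c(C(C)C)cc(C(C)C)cc2C(C)C)CC[C@@H]1c1ccccc1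
A1 | alternative 1 | (4S,5S)-4-[3,4-dimethoxy-2,6-bis(methoxymethoxy)benzoyl]-2-methyl-5-phenylcyclohex-2-en-1-one | COCOc1cc(OC)c(OC)c(OCOC)c1C(=O)[C@H]1C=C(C)C(=O)C[C@@H]1c1ccccc1
A2 | alternative 1 | 3-[3,4-dimethoxy-2,6-bis(methoxymethoxy)phenyl]-3-oxopropanal | COCOc1cc(OC)c(OC)c(OCOC)c1C(=O)CC=O
A3 | alternative 1 | (E)-1-phenylpent-1-en-3-one | CCC(=O)/C=C/c1ccccc1
A4 | alternative 2 | 2-{(tert-butyldimethylsilyloxy)[(1S,2S,6S)-3-methyl-2-(3-methylbut-2-en-1-yl)-6-phenylcyclohex-3-en-1-yl]methyl}-4,5-dimethoxy-3-(triisopropylsilyloxy)phenol (carbinol epimers) | COc1cc(O)c(C(O[Si](C)(C)C(C)(C)C)[C@H]2[C@H](CC=C(C)C)C(C)=CC[C@@H]2c2ccccc2)c(O[Si](C(C)C)(C(C)C)C(C)C)c1OC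
A5 | alternative 2 | 2,3-dimethoxycyclobut-2-en-1-one | COC1=C(OC)C(=O)C1
A6 | alternative 2 | tert-butyl({1-[(1S,2S,6S)-3-methyl-2-(3-methylbut-2-en-1-yl)-6-phenylcyclohex-3-en-1-yl]-3-(triisopropylsilyloxy)prop-2-yn-1-yl}oxy)dimethylsilane (carbinol epimers) | CC(C)[Si](OC#CC(O[Si](C)(C)C(C)(C)C)[C@H]1[C@H](CC=C(C)C)C(C)=CC[C@@H]1c1ccccc1)(C(C)C)C(C)C
A7 | alternative 3 | (2S,3R,4S)-2-(3-methylbut-2-en-1-yl)-4-phenyl-3-[tris(methylsulfanyl)methyl]cyclohexan-1-one (identical with 9) | CSC(SC)(SC)[C@H]1[C@H](CC=C(C)C)C(=O)CC[C@@H]1c1ccccc1
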